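## Analysis of the target

- **Ring system.** The target is a normal-series labdane. Labdane numbering is used throughout, and O13 denotes the ether oxygen. It has a trans-decalin (ring A: C1–C5, C10; ring B: C5–C10). A tetrahydrofuran (ring C: C9, C11, C12, C13, O13) is spiro-fused at C9. A γ-lactone (ring D: C13, C14, C15(=O), O, C16) is spiro-fused at C13.
- **Stereocentres.** There are seven:
  - 3S (equatorial 3β-OAc)
  - 5S (5α-H)
  - 6S (axial 6β-OH, syn-axial to both C19 and C20)
  - 8S (equatorial 8α-CH3)
  - 9R (O13 axial and α, C11 equatorial and β)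
  - 10S (C20 β)
  - 13R
- **How they relate.** Six centres sit on the decalin and can control one another. C13 is remote. It is stereogenic only because its two CH2 arms, C14H2–C15(=O) and C16H2–O, run in opposite directions around the flat ring D.
- **Sensitive groups.**
  - O13 is β to both carbonyl groups (C7 and C15), so base can open ring C by retro-oxa-Michael reaction from either side.
  - C8 is epimerisable.
  - C6/C7 is an α-ketol that can isomerise through an enediol.
  - The acetate must survive to the end.
- **Hard points.**
  - The fully substituted C9 lies next to quaternary C10.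
  - The hydroxyl at C6 sits on the more hindered face.
  - The decalin cannot bias C13.
- **Feature that invites the move.** C13 carries O, C12H2, a two-carbon arm (C14–C15) and a one-carbon arm (C16). This is exactly the spatial order of C13 in (−)-sclareol (OH, C12H2, vinyl, CH3). Sclareol also holds all twenty skeletal carbons and the correct C5 and C10. The target is therefore sclareol with oxygen added at C3, C6, C7, C9, C15 and C16, and with the C8 hydroxyl removed. Ring D can then be closed on the unactivated C16 methyl group.

## Retrosynthetic reasoning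

**Ring B, α-ketol (18 ⇒ 17 ⇒ 16 ⇒ 15).**
- The 6β-OH cannot come from an enolate, because every external oxidant meets C6 from the open α face.
- It is therefore traced to hydride delivery from that α face onto a C6 ketone, which leads back to enone 15.
- The C7 ketone and the C8–H are cut together as a 1,2-hydride shift in the 7α,8α-epoxide 17. The migrating 7β-H lands on the β face of C8, which gives the 8α-methyl group without any base.

**Ring D, key disconnection (15 ⇒ 14).**
- The O–C16 bond is cut, not an acyl bond and not a bond to C13.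
- This turns the spirolactone into a methyl group and an acetic acid arm on C13, which is the differentiated pair that 1 already offers as methyl and vinyl.
- The forward reaction must oxidise one C(sp3)–H bond of C16, directed by the C15 carboxylate, and leave C12–H alone.
- It is placed at the enone stage. There the alkene is electron-poor and the allylic C9–O13 bond no longer ionises.

**Ring C (14 ⇒ 13 ⇒ 12 ⇒ 11).**
- After removal of the C6 carbonyl (allylic oxidation of 13), the C9–O13 bond is cut and C13–O13 is kept, so that the C13–O bond of 1 is never broken.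
- C9 is made electrophilic as one terminus of the C7–C8–C9 allyl cation, generated from allylic alcohol 12 and hence from enone 11.
- O13 can reach only C9, and the alkene ends at C7=C8, where ring B needs it.
- Direct conjugate addition of O13 to 11 would keep the C7 ketone. It would also leave no way to reach a C6 ketone, and so no way to the 6β-alcohol.

**Enone and acid (11 ⇒ 10 ⇒ 8 ⇒ 5).**
- The C7 carbonyl comes from allylic oxidation of the tetrasubstituted alkene in 10.
- The acid comes from the primary alcohol of 8.
- The alkene comes from loss of the C8 hydroxyl of 5, while O13 is masked for the duration of that one operation.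

**Side chain and ring A (5 ⇒ 3 ⇒ 2 ⇒ 1).**
- C15 is oxygenated by anti-Markovnikov hydroboration of the vinyl group.
- The C3 oxygen is traced to an enzymatic C–H hydroxylation of 1 itself, the one position where catalyst control overrides the intrinsic preference for C2.

## Alternatives that were turned down

**Alternative 1:** (textbook) cut C9–C11 and C13–O13.
- *Forward key step.* A C11–C16 furylethyl organometallic adds to a C9 carbonyl group and the furan is oxidised. The 9α-hydroxy butenolide A1 then closes ring C by oxa-Michael addition to C13.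
- *Why turned down.*
  - C13 would be created at a trigonal carbon whose two faces differ only in CH2–O against CH–C(=O) of a flat ring, four bonds from the nearest stereocentre.
  - The addition is reversible, so neither kinetic nor thermodynamic bias can be expected.
  - The fully oxygenated decalin partner also has to be built first, which costs more steps than the whole present route.

**Alternative 2:** cut C4–C5 and C9–C10.
- *Forward key step.* A Ti(III)-mediated radical (or cationic) bicyclisation of epoxy polyene A2 gives 3β-hydroxymanool A3. One step sets C3, C5, C9 and C10.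
- *Why turned down.*
  - The cascade builds only the part of the target that the chiral pool supplies for nothing.
  - A2 needs two separate asymmetric operations (the C13 carbinol and the terminal epoxide) and about six steps.
  - A3 still has C9–H, an unoxidised ring B and an unoxidised C16, so every hard problem is left.

**Alternative 3:** cut the O–C16 bond as a Baeyer–Villiger insertion (strain release).
- *Forward key step.* The spiro-cyclobutanone A4, in which C13 is not yet stereogenic, is ring-expanded to the lactone.
- *Why turned down.*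
  - The two migrating CH2 groups are diastereotopic only through remote centres, so the substrate gives no bias.
  - A catalyst would have to distinguish O13 from C12H2 on a 3,3-disubstituted cyclobutanone.
  - Building A4 (spirolactone, methylenation, ketene [2+2], dechlorination) costs four to five steps for a ring that a single C–H oxidation can close.

Key step: step 9

Assumption: commercial (−)-sclareol is taken as (13R)-labd-14-ene-8α,13-diol of the normal series. The P450 BM3 variant is treated as a catalyst (expressed in E. coli), not as a starting material.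

## Route

Step 1
Reactants: 1 (−)-sclareol [(13R)-labd-14-ene-8α,13-diol]
Product: 2 (13R)-labd-14-ene-3β,8α,13-triol (3β-hydroxysclareol)
Conditions: P450 BM3 variant (clarified lysate), NADP+ (cat.), phosphite dehydrogenase, Na2HPO3, air, KPi buffer pH 8, 25 °C
Reagents that add atoms: dioxygen, O=O
Why: Enzymatic (P450) C–H hydroxylation with retention: the polar diol end anchors the substrate so that ring A faces the ferryl oxygen, and the equatorial C3–H next to the gem-dimethyl group becomes the 3β (3S) alcohol. This hydroxylation of sclareol is known for engineered P450 BM3 variants and for several fungi, whereas chemical hydrogen-atom-transfer oxidants prefer the less hindered C2.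

Step 2
Reactants: 2 (13R)-labd-14-ene-3β,8α,13-triol
Product: 3 (13R)-3β-acetoxylabd-14-ene-8α,13-diol
Conditions: Ac2O, pyridine, 23 °C
Reagents that add atoms: acetic anhydride, CC(=O)OC(C)=O
Why: Chemoselective O-acylation: only the secondary equatorial C3 alcohol reacts under these conditions, and both tertiary alcohols stay free.

Step 3
Reactants: 3 (13R)-3β-acetoxylabd-14-ene-8α,13-diol
Product: 5 (13R)-3β-acetoxylabdane-8α,13,15-triol, via alkylborane 4 (not isolated)
Conditions: 9-BBN (3 equiv), THF, 23 → 50 °C; then NaBO3·4H2O, THF–H2O, 23 °C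
Reagents that add atoms: sodium perborate, [Na+].[Na+].O[B-]1(O)OO[B-](O)(O)OO1
Why: Anti-Markovnikov hydroboration–oxidation of the only alkene, in which boron goes to the terminal C15 next to the fully substituted C13. Perborate is mild enough for the acetate, no stereocentre is touched, and C13 is no longer an acid-labile allylic carbinol.

Step 4
Reactants: 5 (13R)-3β-acetoxylabdane-8α,13,15-triol
Product: 8 (13R)-3β-acetoxylabd-8-ene-13,15-diol, via phenylboronate 6 (not isolated), via alkene phenylboronate 7 (not isolated)
Conditions: PhB(OH)2 (1.05 equiv), toluene, Dean–Stark, 110 °C; then p-TsOH·H2O (5 mol %), 90 °C; aq. sorbitol/Na2CO3 wash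
Reagents that add atoms: none
Why: Transient cyclic boronate protection of the 13,15-diol, then acid-catalysed E1 dehydration of the C8 alcohol under thermodynamic (Zaitsev) control. The boronate lowers the nucleophilicity of O13, which would otherwise capture the C8 cation in a six-membered ring, and equilibration of the alkene isomers should converge on the tetrasubstituted C8=C9 alkene.

Step 5
Reactants: 8 (13R)-3β-acetoxylabd-8-ene-13,15-diol
Product: 10 (13R)-3β-acetoxy-13-hydroxylabd-8-en-15-oic acid, via hydroxy aldehyde 9 (not isolated)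
Conditions: TEMPO (20 mol %), PhI(OAc)2 (2.4 equiv), MeCN–H2O 1:1, 23 °C
Reagents that add atoms: water, O
Why: Oxoammonium-mediated oxidation of the primary alcohol through the aldehyde hydrate to the acid. The tertiary C13 alcohol cannot be oxidised, and the near-neutral medium avoids retro-aldol cleavage and protonation of the alkene.

Step 6
Reactants: 10 (13R)-3β-acetoxy-13-hydroxylabd-8-en-15-oic acid
Product: 11 (13R)-3β-acetoxy-13-hydroxy-7-oxolabd-8-en-15-oic acid
Conditions: Rh2(cap)4 (1 mol %), TBHP (70 % aq., 8 equiv), NaHCO3, DCE, 40 °C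
Reagents that add atoms: tert-butyl hydroperoxide, CC(C)(C)OO
Why: Radical allylic oxidation (H abstraction by tBuOO•, then a mixed peroxide that collapses to the enone). The ring methylene C7 has an axial C–H aligned with the π system and is the least hindered allylic site, whereas C11 is screened by C20 and C1 and C17 is primary.

Step 7
Reactants: 11 (13R)-3β-acetoxy-13-hydroxy-7-oxolabd-8-en-15-oic acid
Product: 13 (13R)-3β-acetoxy-9α,13-epoxylabd-7-en-15-oic acid, via allylic alcohol 12 (not isolated)
Conditions: NaBH4, CeCl3·7H2O, MeOH, −20 °C; concentrate; then 0.5 M HCl, THF, 0 °C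
Reagents that add atoms: none
Why: Luche 1,2-reduction, then dehydrative SN1′ cycloetherification of a monoallylic diol: ionisation of the C7 hydroxyl gives the C7–C8–C9 allyl cation, which O13 can reach only at C9 (five-membered ring, against seven-membered at C7). O13 adds from the α face because C20 covers the β face, which sets 9R (O13 axial, C11 equatorial, also the more stable spiro isomer). The C13–O bond stays intact and the alkene is left at C7=C8.

Step 8
Reactants: 13 (13R)-3β-acetoxy-9α,13-epoxylabd-7-en-15-oic acid
Product: 14 (13R)-3β-acetoxy-9α,13-epoxy-6-oxolabd-7-en-15-oic acid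
Conditions: Rh2(cap)4 (1 mol %), TBHP (70 % aq., 8 equiv), NaHCO3, DCE, 40 °C
Reagents that add atoms: tert-butyl hydroperoxide, CC(C)(C)OO
Why: Radical allylic oxidation: C9 carries no hydrogen, so C6 is the only allylic methylene and C17 is only primary. The buffered medium spares the acid-labile allylic ether, both ether carbons lack α-hydrogens, and C5 stays trans because that is the more stable ring fusion of the 6-ketone.

Step 9
Reactants: 14 (13R)-3β-acetoxy-9α,13-epoxy-6-oxolabd-7-en-15-oic acid
Product: 15 (13R)-3β-acetoxy-9α,13-epoxy-6-oxolabd-7-en-15,16-olide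
Conditions: Pd(OAc)2 (10 mol %), N-acetyl-β-alanine (20 mol %), CsHCO3 (0.5 equiv), TBHP (decane, 2 equiv), HFIP, 60 °C
Reagents that add atoms: none
Why: Proposed new method: carboxylate-directed Pd(II)/Pd(IV) γ-C(sp3)–H lactonisation. The caesium carboxylate of 14 binds Pd(II), and ligand-assisted concerted metalation–deprotonation of a C16–H bond gives the six-membered palladacycle Pd–O–C15–C14–C13–C16. TBHP oxidises it to Pd(IV), and the carboxylate oxygen then displaces palladium at C16 (C(sp3)–O reductive elimination), which forms the O–C16 bond and closes ring D in a 5-exo-tet sense. The closest known reaction types are the Pd(II)/TBHP β-C(sp3)–H lactonisation of free aliphatic acids, the Pd-catalysed γ-methyl arylation and olefination of 3,3-disubstituted acids through the same palladacycle, and Mn- or Pt-catalysed γ-lactonisation of methyl groups; new is the union of γ-palladation with C–O reductive elimination on a β-alkoxy acid. No stereocentre is created: C13 keeps all four bonds, and its sclareol configuration becomes the 13R spiro centre because the methyl arm, not the acetic acid arm, receives the ring oxygen. The selectivity needed is C16–H3 over the equally γ-placed C12–H2, and it rests on the strong preference of metalation for primary C–H and on the strain that palladation of a ring C methylene would put on ring C. C13 bears no hydrogen, so β-C–H activation, desaturation and β-hydride elimination from C16–Pd are all impossible, and loss of O13 as alkoxide is held back because the palladacycle keeps Pd–C16 and C13–O13 away from syn-coplanarity. The enone, the acetate and the fully substituted ether carbons should be inert to TBHP in HFIP, which is why the step follows step 8.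

Step 10
Reactants: 15 (13R)-3β-acetoxy-9α,13-epoxy-6-oxolabd-7-en-15,16-olide
Product: 16 (13R)-3β-acetoxy-9α,13-epoxy-6β-hydroxylabd-7-en-15,16-olide
Conditions: NaBH4, CeCl3·7H2O, MeOH–CH2Cl2, −78 → −40 °C
Reagents that add atoms: none
Why: Luche 1,2-reduction: the β face of C6 is closed by the two syn-axial methyl groups C19 and C20, so hydride must arrive from the α face and gives the axial 6β (6R) alcohol. Lactone and acetate are inert under these conditions.

Step 11
Reactants: 16 (13R)-3β-acetoxy-9α,13-epoxy-6β-hydroxylabd-7-en-15,16-olide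
Product: 17 (13R)-3β-acetoxy-7α,8α;9α,13-diepoxy-6β-hydroxylabdan-15,16-olide
Conditions: dimethyldioxirane, acetone, 0 °C
Reagents that add atoms: dimethyldioxirane, CC1(C)OO1
Why: Neutral dioxirane epoxidation under steric control: in acetone the hydroxyl group directs only weakly. The β face is screened by C20 and by the pseudo-axial C6 hydroxyl, while the α face carries only O13, so the 7α,8α-epoxide should form. The neutral medium spares the doubly allylic system.

Step 12
Reactants: 17 (13R)-3β-acetoxy-7α,8α;9α,13-diepoxy-6β-hydroxylabdan-15,16-olide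
Product: 18 (13R)-3β-acetoxy-6β-hydroxy-7-oxo-9α,13-epoxylabdan-15,16-olide (CNP0325396.1)
Conditions: BF3·OEt2 (0.2 equiv), CH2Cl2, −78 °C
Reagents that add atoms: none
Why: Meinwald rearrangement: the Lewis acid opens the epoxide at tertiary C8, and the 7β-hydrogen, aligned with the β lobe at C8 and anti to the leaving oxygen, migrates to give the C7 ketone. The shift places H on the β face of C8 and so sets the equatorial 8α-methyl group (8S), which is also the thermodynamic epimer, without any base that could open ring C.

## Compound list

1 | (−)-sclareol, (13R)-labd-14-ene-8α,13-diol | C1CC[C@@]2(C)[C@@H](CC[C@@](C)(O)[C@@H]2CC[C@@](C)(O)C=C)C1(C)C | starting material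
2 | (13R)-labd-14-ene-3β,8α,13-triol | O[C@H]1CC[C@@]2(C)[C@@H](CC[C@@](C)(O)[C@@H]2CC[C@@](C)(O)C=C)C1(C)C | intermediate
3 | (13R)-3β-acetoxylabd-14-ene-8α,13-diol | CC(=O)O[C@H]1CC[C@@]2(C)[C@@H](CC[C@@](C)(O)[C@@H]2CC[C@@](C)(O)C=C)C1(C)C | intermediate
4 | 15-(9-borabicyclo[3.3.1]nonan-9-yl) adduct of 3 | CC(=O)O[C@H]1CC[C@@]2(C)[C@@H](CC[C@@](C)(O)[C@@H]2CC[C@@](C)(O)CCB3C4CCCC3CCC4)C1(C)C | intermediate
5 | (13R)-3β-acetoxylabdane-8α,13,15-triol | CC(=O)O[C@H]1CC[C@@]2(C)[C@@H](CC[C@@](C)(O)[C@@H]2CC[C@@](C)(O)CCO)C1(C)C | intermediate
6 | 13,15-O-phenylboronate of 5 | CC(=O)O[C@H]1CC[C@@]2(C)[C@@H](CC[C@@](C)(O)[C@@H]2CC[C@]3(C)CCOB(c4ccccc4)O3)C1(C)C | intermediate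
7 | 13,15-O-phenylboronate of 8 | CC(=O)O[C@H]1CC[C@@]2(C)[C@@H](CCC(C)=C2CC[C@]3(C)CCOB(c4ccccc4)O3)C1(C)C | intermediate
8 | (13R)-3β-acetoxylabd-8-ene-13,15-diol | CC(=O)O[C@H]1CC[C@@]2(C)[C@@H](CCC(C)=C2CC[C@@](C)(O)CCO)C1(C)C | intermediate
9 | (13R)-3β-acetoxy-13-hydroxylabd-8-en-15-al | CC(=O)O[C@H]1CC[C@@]2(C)[C@@H](CCC(C)=C2CC[C@@](C)(O)CC=O)C1(C)C | intermediate
10 | (13R)-3β-acetoxy-13-hydroxylabd-8-en-15-oic acid | CC(=O)O[C@H]1CC[C@@]2(C)[C@@H](CCC(C)=C2CC[C@@](C)(O)CC(=O)O)C1(C)C | intermediate
11 | (13R)-3β-acetoxy-13-hydroxy-7-oxolabd-8-en-15-oic acid | CC(=O)O[C@H]1CC[C@@]2(C)[C@@H](CC(=O)C(C)=C2CC[C@@](C)(O)CC(=O)O)C1(C)C | intermediate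
12 | (13R)-3β-acetoxy-7β,13-dihydroxylabd-8-en-15-oic acid | CC(=O)O[C@H]1CC[C@@]2(C)[C@@H](C[C@H](O)C(C)=C2CC[C@@](C)(O)CC(=O)O)C1(C)C | intermediate
13 | (13R)-3β-acetoxy-9α,13-epoxylabd-7-en-15-oic acid | CC(=O)O[C@H]1CC[C@@]2(C)[C@@H](CC=C(C)[C@]23CC[C@](C)(CC(=O)O)O3)C1(C)C | intermediate
14 | (13R)-3β-acetoxy-9α,13-epoxy-6-oxolabd-7-en-15-oic acid | CC(=O)O[C@H]1CC[C@@]2(C)[C@@H](C(=O)C=C(C)[C@]23CC[C@](C)(CC(=O)O)O3)C1(C)C | intermediate
15 | (13R)-3β-acetoxy-9α,13-epoxy-6-oxolabd-7-en-15,16-olide | CC(=O)O[C@H]1CC[C@@]2(C)[C@@H](C(=O)C=C(C)[C@]23CC[C@@]2(COC(=O)C2)O3)C1(C)C | intermediate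
16 | (13R)-3β-acetoxy-9α,13-epoxy-6β-hydroxylabd-7-en-15,16-olide | CC(=O)O[C@H]1CC[C@@]2(C)[C@@H]([C@H](O)C=C(C)[C@]23CC[C@@]2(COC(=O)C2)O3)C1(C)C | intermediate
17 | (13R)-3β-acetoxy-7α,8α;9α,13-diepoxy-6β-hydroxylabdan-15,16-olide | CC(=O)O[C@H]1CC[C@@]2(C)[C@@H]([C@H](O)[C@H]4O[C@@]4(C)[C@]23CC[C@@]2(COC(=O)C2)O3)C1(C)C | intermediate
18 | (13R)-3β-acetoxy-6β-hydroxy-7-oxo-9α,13-epoxylabdan-15,16-olide (CNP0325396.1) | CC(=O)O[C@H]1CC[C@@]2(C)[C@@H]([C@H](O)C(=O)[C@@H](C)[C@]23CC[C@@]2(COC(=O)C2)O3)C1(C)C | target

## Step count and least certain steps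

Total step count: 12. Longest linear sequence: 12 (the route is fully linear from 1).

**Step 9 (key step, proposed new method).**
- *What may go wrong.*
  - γ-Palladation may be sluggish, because a six-membered palladacycle forms less readily than a five-membered one.
  - O13 can hold palladium in an unproductive O,O-chelate.
  - Ring C may open by β-alkoxide elimination from the C16–Pd intermediate.
- *Fallback.* It sets out from 14 and comes back at 18, uses known chemistry and moves ring D closure to the end. The acid is carried through the ring B steps.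
  - Luche reduction gives (13R)-3β-acetoxy-9α,13-epoxy-6β-hydroxylabd-7-en-15-oic acid F1.
  - Dimethyldioxirane gives (13R)-3β-acetoxy-7α,8α;9α,13-diepoxy-6β-hydroxylabdan-15-oic acid F2.
  - The Lewis-acid hydride shift gives (13R)-3β-acetoxy-9α,13-epoxy-6β-hydroxy-7-oxolabdan-15-oic acid F3.
  - On this alkene-free acid, the known carboxylate-directed manganese/H2O2 γ-lactonisation of primary C–H bonds in HFIP (hydrogen abstraction and rebound instead of metalation) would close ring D to 18. The catalyst enantiomer would be chosen to favour C16 over C12.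

**Step 7.**
- *What may go wrong.*
  - The allyl cation may lose a proton to give ring B dienes.
  - The product may re-ionise, because it is itself a tertiary allylic ether, so that material drains away with time in acid.
- *Fallback.* It sets out from 11 and comes back at 13, and forms the C9–O13 bond by conjugate addition instead of by a cation.
  - Catalytic TfOH closes ring C by oxa-Michael addition to (13R)-3β-acetoxy-9α,13-epoxy-7-oxolabdan-15-oic acid F4.
  - L-Selectride attacks equatorially to give the axial alcohol (13R)-3β-acetoxy-9α,13-epoxy-7α-hydroxylabdan-15-oic acid F5.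
  - POCl3/pyridine removes the alcohol by anti elimination with the axial 8β-H to give 13.

**Step 12.**
- *What may go wrong.*
  - A C9 substituent may migrate to C8 instead of hydride, driven by oxocarbenium formation at C9 (ring expansion of ring C).
  - Ring C may suffer Lewis-acid retro-oxa-Michael opening after the ketone has formed.
- *Fallback.* It sets out from 17 and comes back at 18, and avoids cations.
  - Titanocene(III) chloride with 1,4-cyclohexadiene opens the epoxide to the C8 radical.
  - Hydrogen is delivered anti to the bulky 7α-titanoxy group and gives (13R)-3β-acetoxy-9α,13-epoxy-6β,7α-dihydroxylabdan-15,16-olide F6.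
  - The less hindered C7 alcohol of F6 is then oxidised selectively with Dess–Martin periodinane.

**Step 11.**
- *What may go wrong.* Facial selectivity may be poor if hydrogen bonding to the 6β-hydroxyl draws the oxidant to the β face. Step 12 would then deliver the wrong C8 epimer.
- *Fallback.* It sets out from 15 and comes back at 17, and removes the directing group by inverting the order.
  - Methyl(trifluoromethyl)dioxirane epoxidises the enone under pure steric control to (13R)-3β-acetoxy-7α,8α;9α,13-diepoxy-6-oxolabdan-15,16-olide F7.
  - Luche reduction from the α face then gives 17.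

**Step 4.**
- *What may go wrong.*
  - O13 may capture the C8 cation if the boronate opens.
  - The tertiary C13–O bond may ionise in competition.
  - Equilibration of the alkene isomers may be incomplete.
- *Fallback.* It sets out from 6 and comes back at 8, and avoids carbocations.
  - SOCl2/pyridine at −78 °C eliminates the equatorial C8 chlorosulfite towards the methyl group. This gives the 13,15-O-phenylboronate of (13R)-3β-acetoxylabd-8(17)-ene-13,15-diol F8.
  - The sorbitol wash frees (13R)-3β-acetoxylabd-8(17)-ene-13,15-diol F9.
  - A cobalt(salen)/PhSiH3 hydrogen-atom-transfer isomerisation moves the alkene into the ring to give 8.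

## Further compounds

F1 | step 9 | (13R)-3β-acetoxy-9α,13-epoxy-6β-hydroxylabd-7-en-15-oic acid | CC(=O)O[C@H]1CC[C@@]2(C)[C@@H]([C@H](O)C=C(C)[C@]23CC[C@](C)(CC(=O)O)O3)C1(C)C
F2 | step 9 | (13R)-3β-acetoxy-7α,8α;9α,13-diepoxy-6β-hydroxylabdan-15-oic acid | CC(=O)O[C@H]1CC[C@@]2(C)[C@@H]([C@H](O)[C@H]4O[C@@]4(C)[C@]23CC[C@](C)(CC(=O)O)O3)C1(C)C
F3 | step 9 | (13R)-3β-acetoxy-9α,13-epoxy-6β-hydroxy-7-oxolabdan-15-oic acid | CC(=O)O[C@H]1CC[C@@]2(C)[C@@H]([C@H](O)C(=O)[C@@H](C)[C@]23CC[C@](C)(CC(=O)O)O3)C1(C)C
F4 | step 7 | (13R)-3β-acetoxy-9α,13-epoxy-7-oxolabdan-15-oic acid | CC(=O)O[C@H]1CC[C@@]2(C)[C@@H](CC(=O)[C@@H](C)[C@]23CC[C@](C)(CC(=O)O)O3)C1(C)C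
F5 | step 7 | (13R)-3β-acetoxy-9α,13-epoxy-7α-hydroxylabdan-15-oic acid | CC(=O)O[C@H]1CC[C@@]2(C)[C@@H](C[C@@H](O)[C@@H](C)[C@]23CC[C@](C)(CC(=O)O)O3)C1(C)C
F6 | step 12 | (13R)-3β-acetoxy-9α,13-epoxy-6β,7α-dihydroxylabdan-15,16-olide | CC(=O)O[C@H]1CC[C@@]2(C)[C@@H]([C@H](O)[C@@H](O)[C@@H](C)[C@]23CC[C@@]2(COC(=O)C2)O3)C1(C)C
F7 | step 11 | (13R)-3β-acetoxy-7α,8α;9α,13-diepoxy-6-oxolabdan-15,16-olide | CC(=O)O[C@H]1CC[C@@]2(C)[C@@H](C(=O)[C@H]4O[C@@]4(C)[C@]23CC[C@@]2(COC(=O)C2)O3)C1(C)C
F8 | step 4 | 13,15-O-phenylboronate of (13R)-3β-acetoxylabd-8(17)-ene-13,15-diol | CC(=O)O[C@H]1CC[C@@]2(C)[C@@H](CCC(=C)[C@@H]2CC[C@]3(C)CCOB(c4ccccc4)O3)C1(C)C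
F9 | step 4 | (13R)-3β-acetoxylabd-8(17)-ene-13,15-diol | CC(=O)O[C@H]1CC[C@@]2(C)[C@@H](CCC(=C)[C@@H]2CC[C@@](C)(O)CCO)C1(C)C
A1 | alternative 1 | 3β-acetoxy-6β,9α-dihydroxy-7-oxolabd-13-en-15,16-olide | CC(=O)O[C@H]1CC[C@@]2(C)[C@@H]([C@H](O)C(=O)[C@@H](C)[C@]2(O)CCC2=CC(=O)OC2)C1(C)C
A2 | alternative 2 | (3R,6E,10E,14S)-14,15-epoxygeranyllinalool | C=C[C@](C)(O)CC/C=C(\C)CC/C=C(\C)CC[C@@H]1OC1(C)C
A3 | alternative 2 | 3β-hydroxymanool, (13R)-labda-8(17),14-diene-3β,13-diol | O[C@H]1CC[C@@]2(C)[C@@H](CCC(=C)[C@@H]2CC[C@@](C)(O)C=C)C1(C)C
A4 | alternative 3 | 3β-acetoxy-6β-hydroxy-7-oxo-9α,13-epoxylabdane with C13 spiro-fused to a 3-oxocyclobutane (C14, C15(=O), C16) | CC(=O)O[C@H]1CC[C@@]2(C)[C@@H]([C@H](O)C(=O)[C@@H](C)[C@]23CCC2(CC(=O)C2)O3)C1(C)C
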